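Retrosynthesis: remove the two isovalerates and the acetal mask of the formyl group; exchange C3–O for C3–B; cut C3a–C3 (ring closure); then cut C2–C3, O1–C2 and Cα–C2, all of which are made on one boron atom.
Enabling feature: C3 is a benzylic carbinol carbon whose neighbours C3a and C2 are already joined through C7a–O1. A boron atom set between C3a and C3 therefore expands the furan ring (O1, C2, C3, C3a, C7a) to a six-membered 1,4-benzoxaborinine borate. Its B–C3a bond can slide onto C3, and its boron later becomes the C3 oxygen.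
Forward: the chain Cα→C2→C3 grows on an (S,S)-DICHED alkenylboronic ester by two Matteson homologations, with the iodophenoxide (arene ring, O1) inserted between them. Iodine–lithium exchange closes the boracycle, which contracts to the dihydrofuran ring. Oxidation, desilylation, double acylation and acetal hydrolysis finish the target.
Stereochemistry: C2 and C3 both come from the one diol on boron (chlorides set by the diol, displacements with inversion, migrations and oxidation with retention), which enforces the cis-2,3 pattern against the steric bias. C1' comes from a CBS reduction.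

Key step: step 7

Remark: benzofuran numbering is used (O1, C2, C3, C3a, C4–C7, C7a); Cα is the vinyl carbon on C2 and C1' the side-chain carbinol; the SMILES is read as the cis-(2R,3R),(1'R) isomer.

Step 1
Reactants: 1 1-(4-hydroxy-3-iodophenyl)ethan-1-one
Product: 2 4-[(1R)-1-hydroxyethyl]-2-iodophenol
Conditions: (S)-2-methyl-CBS-oxazaborolidine (10 mol %), BH3·SMe2 (2.2 equiv), THF, 0 °C; MeOH quench
Reagents that add atoms: none
Why: Corey–Bakshi–Shibata reduction, in which the (S)-oxazaborolidine should deliver hydride to the face of the aryl methyl ketone that gives the (R)-carbinol (aryl as the large group), while the phenol is masked in situ as an aryloxyborane and the aryl iodide is inert to borane.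

Step 2
Reactants: 2 4-[(1R)-1-hydroxyethyl]-2-iodophenol
Product: 4 4-[(1R)-1-(tert-butyldimethylsilyloxy)ethyl]-2-iodophenol, via bis-TBS ether 3 (not isolated)
Conditions: TBSCl (2.4 equiv), imidazole, DMF, rt; then K2CO3 (cat.), MeOH, rt
Reagents that add atoms: tert-butyldimethylsilyl chloride, C[Si](C)(Cl)C(C)(C)C
Why: Silyl ether formation followed by selective base-catalysed methanolysis of the aryl silyl ether, which is far more labile than the secondary alkyl silyl ether; the poor silanolate leaving group keeps the free phenoxide from forming a para-quinone methide, so C1' is not scrambled.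

Step 3
Reactants: 5 2-bromo-3,3-diethoxyprop-1-ene; 6 (1S,2S)-1,2-dicyclohexylethane-1,2-diol [(S,S)-DICHED]
Product: 9 (4S,5S)-4,5-dicyclohexyl-2-(3,3-diethoxyprop-1-en-2-yl)-1,3,2-dioxaborolane, via alkenyllithium 7 (not isolated), via lithium triisopropoxyborate 8 (not isolated)
Conditions: n-BuLi, Et2O, −78 °C; B(OiPr)3, −78 °C → rt; Me3SiCl; 6, rt
Reagents that add atoms: triisopropyl borate, CC(C)OB(OC(C)C)OC(C)C
Why: Bromine–lithium exchange gives the α-lithioacrolein acetal, which is borylated (organolithium borylation) and transesterified with the C2-symmetric diol under neutral conditions that spare the acetal.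

Step 4
Reactants: 9 (4S,5S)-4,5-dicyclohexyl-2-(3,3-diethoxyprop-1-en-2-yl)-1,3,2-dioxaborolane
Product: 11 (4S,5S)-2-[(1R)-1-chloro-2-(diethoxymethyl)prop-2-en-1-yl]-4,5-dicyclohexyl-1,3,2-dioxaborolane, via dichloromethyl borate 10 (not isolated)
Conditions: CH2Cl2, n-BuLi, THF, −100 °C (LiCHCl2); add 9; ZnCl2, −100 °C → rt
Reagents that add atoms: dichloromethane, ClCCl
Why: Matteson homologation, in which LiCHCl2 adds to boron and the ZnCl2-assisted 1,2-migration of the alkenyl group displaces one of the diastereotopic chlorides, an (S,S)-diol ester giving the (αR)-chloride (mirror image of the rule that (R,R)-diol esters give αS); this creates C2.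

Step 5
Reactants: 4 4-[(1R)-1-(tert-butyldimethylsilyloxy)ethyl]-2-iodophenol; 11 (4S,5S)-2-[(1R)-1-chloro-2-(diethoxymethyl)prop-2-en-1-yl]-4,5-dicyclohexyl-1,3,2-dioxaborolane
Product: 14 (4S,5S)-2-[(1S)-1-{4-[(1R)-1-(tert-butyldimethylsilyloxy)ethyl]-2-iodophenoxy}-2-(diethoxymethyl)prop-2-en-1-yl]-4,5-dicyclohexyl-1,3,2-dioxaborolane, via lithium aryloxide 12 (not isolated), via aryloxy borate 13 (not isolated)
Conditions: 4, LiN(SiMe3)2, THF, 0 °C; add 11, THF/DMSO, 0 °C → rt
Reagents that add atoms: none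
Why: Matteson-type substitution of an α-chloro boronic ester by an oxygen nucleophile, in which the aryloxide binds to boron and shifts to C2 with inversion (O1–C2 bond); coordination to boron should favour attack at C2 over SN2' attack at the methylene terminus.

Step 6
Reactants: 14 (4S,5S)-2-[(1S)-1-{4-[(1R)-1-(tert-butyldimethylsilyloxy)ethyl]-2-iodophenoxy}-2-(diethoxymethyl)prop-2-en-1-yl]-4,5-dicyclohexyl-1,3,2-dioxaborolane
Product: 16 (4S,5S)-2-[(1R,2R)-1-chloro-2-{4-[(1R)-1-(tert-butyldimethylsilyloxy)ethyl]-2-iodophenoxy}-3-(diethoxymethyl)but-3-en-1-yl]-4,5-dicyclohexyl-1,3,2-dioxaborolane, via dichloromethyl borate 15 (not isolated)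
Conditions: CH2Cl2 (excess), THF, −78 °C, LiN(iPr)2 added slowly; ZnCl2, −78 °C → rt
Reagents that add atoms: dichloromethane, ClCCl
Why: Second Matteson homologation, with LiCHCl2 made in situ by the amide base so that no alkyllithium meets the aryl iodide; C2 migrates with retention and the same diol again sets an (αR)-chloride, now at C3.

Step 7
Reactants: 16 (4S,5S)-2-[(1R,2R)-1-chloro-2-{4-[(1R)-1-(tert-butyldimethylsilyloxy)ethyl]-2-iodophenoxy}-3-(diethoxymethyl)but-3-en-1-yl]-4,5-dicyclohexyl-1,3,2-dioxaborolane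
Product: 19 (4S,5S)-2-[(2S,3R)-5-[(1R)-1-(tert-butyldimethylsilyloxy)ethyl]-2-(3,3-diethoxyprop-1-en-2-yl)-2,3-dihydro-1-benzofuran-3-yl]-4,5-dicyclohexyl-1,3,2-dioxaborolane (boron cis to the C2 side chain; the C2 descriptor reads S only because boron ranks below carbon), via aryllithium 17 (not isolated), via spiro borate 18 (not isolated)
Conditions: n-BuLi (1.0 equiv), THF/Et2O, −100 °C; ZnCl2 (1 equiv), −78 °C → rt
Reagents that add atoms: none
Why: Proposed new method: iodine–lithium exchange at C3a (faster than addition of n-BuLi to a boronic ester, the basis of in situ quench borylations) gives aryllithium 17, which is held next to boron and adds to it to give the six-membered spiro borate 18; the endocyclic B–C3a bond then migrates to C3 with loss of chloride, so the 1,4-benzoxaborinine ring contracts to the dihydrofuran ring and boron ends up exocyclic on C3. The closest known reactions are the Matteson substitution of α-chloro boronic esters by aryl Grignard or aryllithium reagents (here made intramolecular) and the ring-contracting 1,2-migrations of α-halogenated cyclic boranes and cyclic boronate complexes. Ring closure: the temporary six-membered ring forms by attack of C3a on boron, and the five-membered ring forms by a 1,2-metallate shift that amounts to a 5-exo-tet displacement at C3. C3 is controlled by stereospecific inversion of the (1R)-chloride while C2 is a spectator, and because chlorine and the C2 side chain are cis on the boracycle the product carries boron and side chain cis, a pattern that steric control in a direct aryl-to-carbonyl closure would not give. The step needs aryl rather than oxygen migration and no β-elimination of O1: with chlorine equatorial (side chain axial) in the half-chair only the ring B–C3a bond is antiperiplanar to C3–Cl, and the B–C3–C2–O1 torsion is locked gauche in the ring, which blocks the anti elimination open to acyclic β-aryloxy borates. The pendant 1,1-disubstituted alkene, the acetal and the silyl ether should not react with an aryllithium at −100 °C on the time scale of its capture by boron.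

Step 8
Reactants: 19 (4S,5S)-2-[(2S,3R)-5-[(1R)-1-(tert-butyldimethylsilyloxy)ethyl]-2-(3,3-diethoxyprop-1-en-2-yl)-2,3-dihydro-1-benzofuran-3-yl]-4,5-dicyclohexyl-1,3,2-dioxaborolane
Product: 20 (2R,3R)-5-[(1R)-1-(tert-butyldimethylsilyloxy)ethyl]-2-(3,3-diethoxyprop-1-en-2-yl)-2,3-dihydro-1-benzofuran-3-ol
Conditions: H2O2 (30 % aq.), NaOH, THF, 0 °C
Reagents that add atoms: hydrogen peroxide, OO
Why: Oxidation of the C–B bond by alkaline hydrogen peroxide, a boron-to-oxygen 1,2-shift with retention, so the helper atom leaves as the C3 hydroxyl cis to the side chain and the chiral diol is recovered.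

Step 9
Reactants: 20 (2R,3R)-5-[(1R)-1-(tert-butyldimethylsilyloxy)ethyl]-2-(3,3-diethoxyprop-1-en-2-yl)-2,3-dihydro-1-benzofuran-3-ol
Product: 21 (2R,3R)-2-(3,3-diethoxyprop-1-en-2-yl)-5-[(1R)-1-hydroxyethyl]-2,3-dihydro-1-benzofuran-3-ol
Conditions: Bu4NF, THF, 0 °C → rt
Reagents that add atoms: none
Why: Fluoride-induced desilylation cleaves only the Si–O bond, so C1' keeps its configuration and the acetal and the allylic aryl ether are untouched.

Step 10
Reactants: 21 (2R,3R)-2-(3,3-diethoxyprop-1-en-2-yl)-5-[(1R)-1-hydroxyethyl]-2,3-dihydro-1-benzofuran-3-ol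
Product: 22 (1R)-1-[(2R,3R)-2-(3,3-diethoxyprop-1-en-2-yl)-3-(3-methylbutanoyloxy)-2,3-dihydro-1-benzofuran-5-yl]ethyl 3-methylbutanoate
Conditions: isovaleric anhydride (3 equiv), DMAP (0.2 equiv), pyridine, CH2Cl2, 0 °C
Reagents that add atoms: isovaleric anhydride, CC(C)CC(=O)OC(=O)CC(C)C
Why: DMAP-catalysed acylation of both secondary benzylic alcohols breaks no C–O bond (retention at C3 and C1'), the masked aldehyde rules out lactol formation with the cis C3 hydroxyl, and the weak base and low temperature should keep E2 loss of the C3 ester to the benzofuran slow.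

Step 11
Reactants: 22 (1R)-1-[(2R,3R)-2-(3,3-diethoxyprop-1-en-2-yl)-3-(3-methylbutanoyloxy)-2,3-dihydro-1-benzofuran-5-yl]ethyl 3-methylbutanoate
Product: 23 (1R)-1-[(2R,3R)-3-(3-methylbutanoyloxy)-2-(3-oxoprop-1-en-2-yl)-2,3-dihydro-1-benzofuran-5-yl]ethyl 3-methylbutanoate (CNP0316116.1)
Conditions: 10 % aq. oxalic acid on silica gel, CH2Cl2, rt
Reagents that add atoms: water, O
Why: Mild acid hydrolysis of an α,β-unsaturated acetal through an allyl-stabilised oxocarbenium ion, which should be much faster than ionisation of the two benzylic esters and touches no stereocentre.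

Compound list
1 | 1-(4-hydroxy-3-iodophenyl)ethan-1-one | CC(=O)c1ccc(O)c(I)c1 | starting material
2 | 4-[(1R)-1-hydroxyethyl]-2-iodophenol | C[C@@H](O)c1ccc(O)c(I)c1 | intermediate
3 | bis-TBS ether of 2 | C[C@@H](O[Si](C)(C)C(C)(C)C)c1ccc(O[Si](C)(C)C(C)(C)C)c(I)c1 | intermediate
4 | 4-[(1R)-1-(tert-butyldimethylsilyloxy)ethyl]-2-iodophenol | C[C@@H](O[Si](C)(C)C(C)(C)C)c1ccc(O)c(I)c1 | intermediate
5 | 2-bromo-3,3-diethoxyprop-1-ene | C=C(Br)C(OCC)OCC | starting material
6 | (1S,2S)-1,2-dicyclohexylethane-1,2-diol | O[C@@H](C1CCCCC1)[C@@H](O)C1CCCCC1 | starting material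
7 | (3,3-diethoxyprop-1-en-2-yl)lithium | [Li]C(=C)C(OCC)OCC | intermediate
8 | lithium (3,3-diethoxyprop-1-en-2-yl)triisopropoxyborate | [Li+].C=C(C(OCC)OCC)[B-](OC(C)C)(OC(C)C)OC(C)C | intermediate
9 | (4S,5S)-4,5-dicyclohexyl-2-(3,3-diethoxyprop-1-en-2-yl)-1,3,2-dioxaborolane | C=C(C(OCC)OCC)B1O[C@@H](C2CCCCC2)[C@H](C2CCCCC2)O1 | intermediate
10 | lithium (dichloromethyl)borate of 9 | [Li+].C=C(C(OCC)OCC)[B-]1(C(Cl)Cl)O[C@@H](C2CCCCC2)[C@H](C2CCCCC2)O1 | intermediate
11 | (4S,5S)-2-[(1R)-1-chloro-2-(diethoxymethyl)prop-2-en-1-yl]-4,5-dicyclohexyl-1,3,2-dioxaborolane | C=C(C(OCC)OCC)[C@H](Cl)B1O[C@@H](C2CCCCC2)[C@H](C2CCCCC2)O1 | intermediate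
12 | lithium 4-[(1R)-1-(tert-butyldimethylsilyloxy)ethyl]-2-iodophenoxide | [Li+].C[C@@H](O[Si](C)(C)C(C)(C)C)c1ccc([O-])c(I)c1 | intermediate
13 | lithium aryloxyborate from 11 and 12 | [Li+].C=C(C(OCC)OCC)[C@H](Cl)[B-]1(Oc2ccc([C@@H](C)O[Si](C)(C)C(C)(C)C)cc2I)O[C@@H](C2CCCCC2)[C@H](C2CCCCC2)O1 | intermediate
14 | (1S)-α-aryloxy allylboronic ester (full name in step 5) | C=C(C(OCC)OCC)[C@@H](Oc1ccc([C@@H](C)O[Si](C)(C)C(C)(C)C)cc1I)B1O[C@@H](C2CCCCC2)[C@H](C2CCCCC2)O1 | intermediate
15 | lithium (dichloromethyl)borate of 14 | [Li+].C=C(C(OCC)OCC)[C@@H](Oc1ccc([C@@H](C)O[Si](C)(C)C(C)(C)C)cc1I)[B-]1(C(Cl)Cl)O[C@@H](C2CCCCC2)[C@H](C2CCCCC2)O1 | intermediate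
16 | (1R,2R)-α-chloro-β-aryloxy boronic ester (full name in step 6) | C=C(C(OCC)OCC)[C@@H](Oc1ccc([C@@H](C)O[Si](C)(C)C(C)(C)C)cc1I)[C@H](Cl)B1O[C@@H](C2CCCCC2)[C@H](C2CCCCC2)O1 | intermediate
17 | aryllithium from 16 (lithium in place of iodine at C3a) | C=C(C(OCC)OCC)[C@@H](Oc1ccc([C@@H](C)O[Si](C)(C)C(C)(C)C)cc1[Li])[C@H](Cl)B1O[C@@H](C2CCCCC2)[C@H](C2CCCCC2)O1 | intermediate
18 | lithium spiro borate: 1,4-benzoxaborinine ring (O1, C2, C3, B, C3a, C7a) spiro at boron to the DICHED dioxaborolane, chlorine on C3 cis to the C2 side chain | [Li+].C=C(C(OCC)OCC)[C@H]1Oc2ccc([C@@H](C)O[Si](C)(C)C(C)(C)C)cc2[B-]2(O[C@@H](C3CCCCC3)[C@H](C3CCCCC3)O2)[C@H]1Cl | intermediate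
19 | cis-3-boryl-2,3-dihydrobenzofuran (full name in step 7) | C=C(C(OCC)OCC)[C@H]1Oc2ccc([C@@H](C)O[Si](C)(C)C(C)(C)C)cc2[C@H]1B1O[C@@H](C2CCCCC2)[C@H](C2CCCCC2)O1 | intermediate
20 | (2R,3R)-5-[(1R)-1-(tert-butyldimethylsilyloxy)ethyl]-2-(3,3-diethoxyprop-1-en-2-yl)-2,3-dihydro-1-benzofuran-3-ol | C=C(C(OCC)OCC)[C@H]1Oc2ccc([C@@H](C)O[Si](C)(C)C(C)(C)C)cc2[C@H]1O | intermediate
21 | (2R,3R)-2-(3,3-diethoxyprop-1-en-2-yl)-5-[(1R)-1-hydroxyethyl]-2,3-dihydro-1-benzofuran-3-ol | C=C(C(OCC)OCC)[C@H]1Oc2ccc([C@@H](C)O)cc2[C@H]1O | intermediate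
22 | (1R)-1-[(2R,3R)-2-(3,3-diethoxyprop-1-en-2-yl)-3-(3-methylbutanoyloxy)-2,3-dihydro-1-benzofuran-5-yl]ethyl 3-methylbutanoate | C=C(C(OCC)OCC)[C@H]1Oc2ccc([C@@H](C)OC(=O)CC(C)C)cc2[C@H]1OC(=O)CC(C)C | intermediate
23 | (1R)-1-[(2R,3R)-3-(3-methylbutanoyloxy)-2-(3-oxoprop-1-en-2-yl)-2,3-dihydro-1-benzofuran-5-yl]ethyl 3-methylbutanoate | C=C(C=O)[C@H]1Oc2ccc([C@@H](C)OC(=O)CC(C)C)cc2[C@H]1OC(=O)CC(C)C | target

Total step count: 11. Longest linear sequence: 9 steps (steps 3–11 from 5; equally steps 1, 2 and 5–11 from 1).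

Steps most likely to fail

1. Step 7. Three things may go wrong. n-BuLi may add to boron in competition with the exchange. A diol oxygen may migrate instead of the aryl carbon, from the conformer with axial chlorine. The borate may break down by loss of aryloxide. The fallback uses known chemistry only and closes the same bond at the carbonyl level; it sets out from 16 and comes back at 20. Buffered H2O2 (NaHCO3, THF/H2O) would oxidise the α-chloro boronic ester 16 to (2R)-2-{4-[(1R)-1-(tert-butyldimethylsilyloxy)ethyl]-2-iodophenoxy}-3-(diethoxymethyl)but-3-enal F1. An intramolecular Nozaki–Hiyama–Kishi reaction (CrCl2, cat. NiCl2, DMF) would close C3a–C3 to the C3-epimeric (2R)-5-[(1R)-1-(tert-butyldimethylsilyloxy)ethyl]-2-(3,3-diethoxyprop-1-en-2-yl)-2,3-dihydro-1-benzofuran-3-ols F2. Dess–Martin oxidation would give 5-[(1R)-1-(tert-butyldimethylsilyloxy)ethyl]-2-(3,3-diethoxyprop-1-en-2-yl)-1-benzofuran-3(2H)-one F3, whose C2 is configurationally labile. Asymmetric transfer hydrogenation under dynamic kinetic resolution (RuCl(p-cymene)[(S,S)-TsDPEN], HCO2H/Et3N) would then add hydride anti to the C2 side chain and give the cis alcohol 20.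

2. Step 5. The weakly nucleophilic, ortho-hindered aryloxide may displace slowly. This leaves time for chloride-induced epimerisation of the allylic α-chloro boronic ester and for SN2' attack at the methylene terminus. The fallback leaves boron chemistry, sets out from 4 and 5 and comes back at 20. Alkenyllithium 7 (from 5 and n-BuLi) would add to ethyl glyoxylate (CCOC(=O)C=O) to give racemic ethyl 3-(diethoxymethyl)-2-hydroxybut-3-enoate F4. A Mitsunobu etherification with 4 (PPh3, DIAD) would give ethyl 2-{4-[(1R)-1-(tert-butyldimethylsilyloxy)ethyl]-2-iodophenoxy}-3-(diethoxymethyl)but-3-enoate F5. Iodine–magnesium exchange with iPrMgCl·LiCl at −40 °C (Parham-type cyclisation onto the ester) would close C3a–C3 to ketone F3. The transfer hydrogenation with dynamic kinetic resolution described above would then set C2 and C3 together and give 20.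

3. Step 6. The electron-poor α-aryloxy allyl group may migrate sluggishly from borate 15, and the β-aryloxy boronic ester product may lose aryloxide by β-elimination under ZnCl2. The fallback puts C3 in at the aldehyde level instead of as a chloride; it sets out from 14 and comes back at 20. Preformed methoxy(phenylthio)methyllithium, LiCH(OMe)SPh, would add to 14. HgCl2-induced migration would then give the α-methoxy boronic ester (4S,5S)-2-[(2R)-2-{4-[(1R)-1-(tert-butyldimethylsilyloxy)ethyl]-2-iodophenoxy}-3-(diethoxymethyl)-1-methoxybut-3-en-1-yl]-4,5-dicyclohexyl-1,3,2-dioxaborolane F6. Buffered H2O2 would convert this into aldehyde F1, which would be carried through F2 and F3 to 20 as in the first fallback.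

Further compounds
F1 | step 7 | (2R)-2-{4-[(1R)-1-(tert-butyldimethylsilyloxy)ethyl]-2-iodophenoxy}-3-(diethoxymethyl)but-3-enal | C=C(C(OCC)OCC)[C@@H](Oc1ccc([C@@H](C)O[Si](C)(C)C(C)(C)C)cc1I)C=O
F2 | step 7 | (2R)-5-[(1R)-1-(tert-butyldimethylsilyloxy)ethyl]-2-(3,3-diethoxyprop-1-en-2-yl)-2,3-dihydro-1-benzofuran-3-ol, both C3 epimers | C=C(C(OCC)OCC)[C@H]1Oc2ccc([C@@H](C)O[Si](C)(C)C(C)(C)C)cc2C1O
F3 | step 7 | 5-[(1R)-1-(tert-butyldimethylsilyloxy)ethyl]-2-(3,3-diethoxyprop-1-en-2-yl)-1-benzofuran-3(2H)-one, C2 labile | C=C(C(OCC)OCC)C1Oc2ccc([C@@H](C)O[Si](C)(C)C(C)(C)C)cc2C1=O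
F4 | step 5 | ethyl 3-(diethoxymethyl)-2-hydroxybut-3-enoate, racemic | CCOC(=O)C(O)C(=C)C(OCC)OCC
F5 | step 5 | ethyl 2-{4-[(1R)-1-(tert-butyldimethylsilyloxy)ethyl]-2-iodophenoxy}-3-(diethoxymethyl)but-3-enoate, both C2 epimers | CCOC(=O)C(Oc1ccc([C@@H](C)O[Si](C)(C)C(C)(C)C)cc1I)C(=C)C(OCC)OCC
F6 | step 6 | (4S,5S)-2-[(2R)-2-{4-[(1R)-1-(tert-butyldimethylsilyloxy)ethyl]-2-iodophenoxy}-3-(diethoxymethyl)-1-methoxybut-3-en-1-yl]-4,5-dicyclohexyl-1,3,2-dioxaborolane | C=C(C(OCC)OCC)[C@@H](Oc1ccc([C@@H](C)O[Si](C)(C)C(C)(C)C)cc1I)C(OC)B1O[C@@H](C2CCCCC2)[C@H](C2CCCCC2)O1
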